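The earlier runs and the new flask were computed with made-up constants; scatter was added.

Time is what the larch run has to offer: after its feed ends, its electrophile keeps falling, but ever more slowly.

the same everywhere: electrophile 0.020 M (fed, over 2.0 min)

| flask | nucleophile | free base | remark | time |
|---|---|---|---|---|
| larch | 0.024 M | 0.015 M | run made earlier |  |
| epsilon | 0.0240 M | 0.0200 M |  | 8.0 min |
| delta | 0.0240 M | 0.0260 M |  | 8.0 min |
| zeta | 0.0240 M | 0.0340 M |  | 8.0 min |

larch run (percent of the electrophile charged)

| time / min | electrophile / % | target / % |
|---|---|---|
| 0.667 | 29.9 | 4.4 |
| 2.00 | 71.5 | 23.7 |
| 4.00 | 45.9 | 33.8 |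
| 6.00 | 32.7 | 37.2 |
| 8.00 | 27.0 | 36.0 |

(each reading ± 1 percentage point)

- the numbers in the tables scatter with a standard deviation of 1 percentage point
- percentages count the whole charge, also what has not yet gone in
- no earlier run changes the charge of free base; that part of a forecast is a guess

- part of the electrophile that has reacted at the end, epsilon
- part of the electrophile that has reacted at the end, delta
- part of the electrophile that has reacted at the end, zeta
- what raising the concentration of free base from its lowest to its highest value here does to the part of the electrophile that has reacted (changes below 5 percentage points count as none) (no change / it falls / it rises)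

Read as a pseudo-first-order loss, the larch electrophile falls at 0.222 min⁻¹ between 2.00 min and 4.00 min, then at 0.170 min⁻¹ up to 6.00 min. The late loss rate λ, the logarithm of the ratio of the last two readings divided by the time between them, is 0.0958 min⁻¹, a reading that carries their scatter.

These rates give a bracket for the new flasks. From below stands the larch end, 73.0% reacted, on the assumption that more free base slows nothing. From above, the early rate held from 2.00 min to 8.0 min gives 81.1%. That upper end can be drawn in. Counting at most one free base per electrophile reacted, larch has used at most 0.0135 M by 6.00 min, less than its 0.015 M, yet its rate has already fallen. With less electrophile reacted than free base charged, extra free base therefore looks to have little to relieve in larch before that time. Following larch to 6.00 min and then holding 0.170 min⁻¹ gives 76.7%. This reckoning expects all three flasks between 73.0% and 76.7%, a span under the margin, so no change; the base dependence remains a guess.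

The forecast differs, with 83%, 88% and 91%, and says it rises, holding of larch that “acid scavenging appears to limit it”.

The flasks give 73.5%, 73.6% and 73.7%, inside the bracket and below the forecast: no change, with 0.23 percentage points between lowest and highest free base.

    electrophile + target → side product (k = 0.160 L mol⁻¹ s⁻¹)
    nucleophile + acid set free ⇌ protonated nucleophile, settled at all times (K = 7900 L mol⁻¹)
    acid set free + free base ⇌ salt of the base (K = 77.0 L mol⁻¹, k = 0.550 L mol⁻¹ s⁻¹)
    electrophile + nucleophile → acid set free + target (k = 0.280 L mol⁻¹ s⁻¹)
    acid set free → by-product carried off (k = 0.00150 s⁻¹)

At the end of epsilon, protonated nucleophile stands at 0.00999 M, far above the 4.27 × 10⁻⁴ M of salt of the base. Of the free base, 98% remains. Carried from epsilon's 26.5% at 8.0 min, λ gives 0.0268% at 80.0 min, where epsilon holds 0.0300%. Carried from zeta's 26.3%, it gives 3.20% at 30 min, where zeta holds 3.01%.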